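**Assumption:** (+)-catechin [(2R,3S), sold as the hydrate] and 3,4,5-tris(benzyloxy)benzoic acid are taken as cheap commercial starting materials. Both stereocentres of the target are therefore bought with (+)-catechin and the route only has to preserve them.

## Retrosynthetic overview

1. Target ⇒ its hexa-O-benzyl ether; the last step is a global hydrogenolysis that forms no skeletal bond.
2. Key disconnections: the two aryl ester C–O bonds O5–C(=O) and O7–C(=O) ⇒ (+)-catechin + 2 × 3,4,5-tris(benzyloxy)benzoyl chloride. Both bonds are made in one pot while the B-ring catechol is masked in the flask as a cyclic phenylboronate (the new, site-selective step).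
3. Acid chloride ⇒ commercial 3,4,5-tris(benzyloxy)benzoic acid.
4. Rings: none is formed. The chroman ring with its 2,3-trans (2R,3S) centres and all aromatic rings come intact from the starting materials.

## Route

Step 1
Reactants: 1 3,4,5-tris(benzyloxy)benzoic acid
Product: 2 3,4,5-tris(benzyloxy)benzoyl chloride
Conditions: (COCl)2 (1.5 eq), DMF (cat.), CH2Cl2, 0 °C → rt, 2 h; evaporate, strip twice with toluene, use crude
Reagents that add atoms: oxalyl chloride, ClC(=O)C(=O)Cl
Why: DMF-catalysed (Vilsmeier-type) acid chloride formation is routine for this acid, the aryl benzyl ethers tolerate it and all by-products are volatile; no stereocentre is involved.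

Step 2
Reactants: 3 (+)-catechin [(2R,3S)-2-(3,4-dihydroxyphenyl)chromane-3,5,7-triol, 2,3-trans], 4 phenylboronic acid, 2 3,4,5-tris(benzyloxy)benzoyl chloride
Product: 7 5,7-bis-O-[3,4,5-tris(benzyloxy)benzoyl]-(+)-catechin, via catechin B-ring phenylboronate 5 (not isolated), via bis-aroylated B-ring phenylboronate 6 (not isolated)
Conditions: 3 (dried), 4 (1.05 eq), 4 Å MS, THF, rt, 2 h; then iPr2NEt (2.6 eq), 2 (2.15 eq), −20 °C → rt, 6 h; then pinacol (2 eq), rt, 1 h; citric acid work-up, SiO2
Reagents that add atoms: none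
Why: Proposed new method: a one-pot, boron-templated site-selective double O-aroylation of an unprotected flavan-3-ol — PhB(OH)2 condenses only with the B-ring catechol (the sole pair of hydroxyls that can close a five-membered 1,3,2-benzodioxaborole; O3/O5 would need an eight-membered ring), and in the trigonal boronate the O3′/O4′ lone pairs are donated into boron and carry no acidic proton, so with the hindered, non-coordinating base iPr2NEt (chosen to avoid a nucleophilic tetracoordinate "ate" complex) only the A-ring phenols (pKa ≈ 9) are deprotonated and aroylated by 2, the hindered neutral 3-OH being inert to an aroyl chloride without DMAP, after which neutral transesterification to pinacol (PhBpin is the more stable ester) frees the catechol without touching the new aryl esters; the closest known reaction types are transient boronic-ester masking of diols in carbohydrate acylation and borate masking of catechols during N-acylation or O-alkylation, combined with Einhorn-type phenol aroylation; no stereocentre is formed and C2/C3 are untouched (the masked catechol also blocks the quinone-methide path to C2 epimerisation).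

Step 3
Reactants: 7 5,7-bis-O-[3,4,5-tris(benzyloxy)benzoyl]-(+)-catechin
Product: 8 (+)-catechin 5,7-di-O-gallate [(2R,3S); target]
Conditions: H2 (1 atm), 20% Pd(OH)2/C, THF–EtOAc 1:1, rt, 3 h; filter under N2, RP-C18 (MeCN/H2O, 0.1% HCO2H), lyophilise
Reagents that add atoms: none
Why: Pd-catalysed hydrogenolysis (O-debenzylation) removes the six aryl benzyl ethers while the aryl esters, the 3-OH and the cyclic C2–O1 ether survive, as is usual for benzylated catechin gallates; the aprotic, base-free medium prevents ester solvolysis or migration, and C2/C3 are not touched.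

## Compound list

1 | 3,4,5-tris(benzyloxy)benzoic acid | OC(=O)c1cc(OCc2ccccc2)c(OCc2ccccc2)c(OCc2ccccc2)c1 | starting material
2 | 3,4,5-tris(benzyloxy)benzoyl chloride | ClC(=O)c1cc(OCc2ccccc2)c(OCc2ccccc2)c(OCc2ccccc2)c1 | intermediate
3 | (+)-catechin, (2R,3S)-2-(3,4-dihydroxyphenyl)chromane-3,5,7-triol | Oc1cc(O)c2c(c1)O[C@H](c1ccc(O)c(O)c1)[C@@H](O)C2 | starting material
4 | phenylboronic acid | OB(O)c1ccccc1 | starting material
5 | catechin B-ring phenylboronate, (2R,3S)-2-(2-phenyl-1,3,2-benzodioxaborol-5-yl)chromane-3,5,7-triol | Oc1cc(O)c2c(c1)O[C@H](c1ccc3OB(c4ccccc4)Oc3c1)[C@@H](O)C2 | intermediate (not isolated)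
6 | bis-aroylated B-ring phenylboronate, 5,7-bis-O-[3,4,5-tris(benzyloxy)benzoyl]-(+)-catechin 3′,4′-O-phenylboronate | O=C(Oc1cc(OC(=O)c2cc(OCc3ccccc3)c(OCc3ccccc3)c(OCc3ccccc3)c2)c2c(c1)O[C@H](c1ccc3OB(c4ccccc4)Oc3c1)[C@@H](O)C2)c1cc(OCc2ccccc2)c(OCc2ccccc2)c(OCc2ccccc2)c1 | intermediate (not isolated)
7 | 5,7-bis-O-[3,4,5-tris(benzyloxy)benzoyl]-(+)-catechin (2R,3S) | O=C(Oc1cc(OC(=O)c2cc(OCc3ccccc3)c(OCc3ccccc3)c(OCc3ccccc3)c2)c2c(c1)O[C@H](c1ccc(O)c(O)c1)[C@@H](O)C2)c1cc(OCc2ccccc2)c(OCc2ccccc2)c(OCc2ccccc2)c1 | intermediate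
8 | (+)-catechin 5,7-di-O-gallate (2R,3S) | O=C(Oc1cc(OC(=O)c2cc(O)c(O)c(O)c2)c2c(c1)O[C@H](c1ccc(O)c(O)c1)[C@@H](O)C2)c1cc(O)c(O)c(O)c1 | target

## Step count and risks

Total step count: 3. Longest linear sequence: 3 steps (1 → 2 → 7 → 8); 2 steps from (+)-catechin.

**Step 2 (proposed new step, most likely to fail).** The risks are partial acylation of the B-ring if the boronate opens under the basic conditions, and mixtures of mono-, di- and 3-O-acylated products. The fallback uses known chemistry only, sets out from 3 and comes back to the route at 8. Compound 3 is treated with dichlorodiphenylmethane and K2CO3 in MeCN at rt under N2 to give 3′,4′-O-diphenylmethylene-(+)-catechin F2; only the catechol can bridge one carbon with two oxygens. The A-ring phenols of F2 are then aroylated with 2 (2.2 eq) and iPr2NEt in THF at 0 °C to give 5,7-bis-O-[3,4,5-tris(benzyloxy)benzoyl]-3′,4′-O-diphenylmethylene-(+)-catechin F3. Hydrogenolysis under the conditions of step 3 cleaves the six benzyl ethers and the diphenylmethylene ketal together and gives 8. This costs one more isolated step (4 in total).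

**Step 3.** The risks are solvolysis or migration of the activated A-ring aryl esters, slow or incomplete sixfold debenzylation, reductive opening of the benzylic C2–O1 bond, and air oxidation of the product. The fallback replaces hydrogenolysis by fluoride-labile protection of the galloyl donor; it sets out from 3 and comes back at 8. Gallic acid F4 (commercial) is persilylated with TBSCl and imidazole in DMF to tert-butyldimethylsilyl 3,4,5-tris(tert-butyldimethylsilyloxy)benzoate F5. The silyl ester is converted directly under neutral conditions with (COCl)2 and catalytic DMF in CH2Cl2 into 3,4,5-tris(tert-butyldimethylsilyloxy)benzoyl chloride F6. Compound 3 is masked in the flask as 5 exactly as in step 2 and aroylated with F6 and iPr2NEt to the silylated bis-aroylated B-ring phenylboronate F7. Pinacol then releases 5,7-bis-O-[3,4,5-tris(tert-butyldimethylsilyloxy)benzoyl]-(+)-catechin F8. HF·pyridine in THF/pyridine at 0 °C removes the six aryl silyl ethers without reducing anything or attacking the aryl esters and gives 8.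

**Step 1.** The risks are traces of HCl or oxalyl chloride carried into step 2, where they would strip the boronate or acylate unselectively, and hydrolysis of the moisture-sensitive chloride. The fallback avoids an acyl halide altogether; it sets out from 1 and comes back at 7. Two equivalents of 1 are dehydrated with N,N′-diisopropylcarbodiimide (0.5 eq per acid) in CH2Cl2 at 0 °C to the symmetric 3,4,5-tris(benzyloxy)benzoic anhydride F1. F1 (2.3 eq) is used in place of 2 in step 2 (iPr2NEt, THF/MeCN, rt → 40 °C) via the same in-flask compounds 5 and 6 to give 7. The milder donor further favours phenoxide over the 3-OH, and the liberated 1 is recovered.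

## Further compounds

F1 | step 1 | 3,4,5-tris(benzyloxy)benzoic anhydride | O=C(OC(=O)c1cc(OCc2ccccc2)c(OCc2ccccc2)c(OCc2ccccc2)c1)c1cc(OCc2ccccc2)c(OCc2ccccc2)c(OCc2ccccc2)c1
F2 | step 2 | 3′,4′-O-diphenylmethylene-(+)-catechin, (2R,3S)-2-(2,2-diphenyl-1,3-benzodioxol-5-yl)chromane-3,5,7-triol | Oc1cc(O)c2c(c1)O[C@H](c1ccc3OC(c4ccccc4)(c4ccccc4)Oc3c1)[C@@H](O)C2
F3 | step 2 | 5,7-bis-O-[3,4,5-tris(benzyloxy)benzoyl]-3′,4′-O-diphenylmethylene-(+)-catechin | O=C(Oc1cc(OC(=O)c2cc(OCc3ccccc3)c(OCc3ccccc3)c(OCc3ccccc3)c2)c2c(c1)O[C@H](c1ccc3OC(c4ccccc4)(c4ccccc4)Oc3c1)[C@@H](O)C2)c1cc(OCc2ccccc2)c(OCc2ccccc2)c(OCc2ccccc2)c1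
F4 | step 3 | gallic acid (commercial input of the fallback) | OC(=O)c1cc(O)c(O)c(O)c1
F5 | step 3 | tert-butyldimethylsilyl 3,4,5-tris(tert-butyldimethylsilyloxy)benzoate | CC(C)(C)[Si](C)(C)OC(=O)c1cc(O[Si](C)(C)C(C)(C)C)c(O[Si](C)(C)C(C)(C)C)c(O[Si](C)(C)C(C)(C)C)c1
F6 | step 3 | 3,4,5-tris(tert-butyldimethylsilyloxy)benzoyl chloride | ClC(=O)c1cc(O[Si](C)(C)C(C)(C)C)c(O[Si](C)(C)C(C)(C)C)c(O[Si](C)(C)C(C)(C)C)c1
F7 | step 3 | 5,7-bis-O-[3,4,5-tris(tert-butyldimethylsilyloxy)benzoyl]-(+)-catechin 3′,4′-O-phenylboronate | O=C(Oc1cc(OC(=O)c2cc(O[Si](C)(C)C(C)(C)C)c(O[Si](C)(C)C(C)(C)C)c(O[Si](C)(C)C(C)(C)C)c2)c2c(c1)O[C@H](c1ccc3OB(c4ccccc4)Oc3c1)[C@@H](O)C2)c1cc(O[Si](C)(C)C(C)(C)C)c(O[Si](C)(C)C(C)(C)C)c(O[Si](C)(C)C(C)(C)C)c1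
F8 | step 3 | 5,7-bis-O-[3,4,5-tris(tert-butyldimethylsilyloxy)benzoyl]-(+)-catechin | O=C(Oc1cc(OC(=O)c2cc(O[Si](C)(C)C(C)(C)C)c(O[Si](C)(C)C(C)(C)C)c(O[Si](C)(C)C(C)(C)C)c2)c2c(c1)O[C@H](c1ccc(O)c(O)c1)[C@@H](O)C2)c1cc(O[Si](C)(C)C(C)(C)C)c(O[Si](C)(C)C(C)(C)C)c(O[Si](C)(C)C(C)(C)C)c1
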